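**Retrosynthetic overview**
1. Target 13 ⇐ penta-MOM biflavanone 12 by global acetal cleavage; the 4'-OMe is carried from the first step.
2. 12 ⇐ acyclic dialdehyde 9: C4–C3 and C4''–C3'' are each made by a carbene-generated acyl anion equivalent (alkyne hydroacylation, then intramolecular Stetter); the C3–C3'' bond is the alkyne of 9.
3. 9 ⇐ (S,S)-ynediol 6 + two molecules of phenol 8; a double Mitsunobu with inversion sets C2 and C2''.
4. 6 ⇐ 4-methoxybenzaldehyde 1 + ethynyltrimethylsilane 2 + 4-(methoxymethoxy)benzaldehyde 5 by two catalytic asymmetric alkynylations; 8 ⇐ 2,4,6-trihydroxybenzaldehyde 7.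
5. Ring order: all benzene rings are bought; the two pyranone rings (unit 1 = 4-methoxyphenyl half, unit 2 = 4-hydroxyphenyl half) are closed last, one after the other, in step 6.

Assumption: the (R,R)-ProPhenol ligand is taken to give the carbinol configuration drawn in 3 and 6 (if the facial sense proves opposite, its mirror image is used), and 5 is taken as a catalogue compound.

**Step 1**
Reactants: 1 4-methoxybenzaldehyde; 2 ethynyltrimethylsilane
Product: 3 (S)-1-(4-methoxyphenyl)-3-(trimethylsilyl)prop-2-yn-1-ol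
Conditions: 2 (3 equiv), Me2Zn (3 equiv), 2,6-bis{[(2R)-2-(hydroxydiphenylmethyl)pyrrolidin-1-yl]methyl}-4-methylphenol ((R,R)-ProPhenol, 20 mol %), Ph3PO (40 mol %), toluene, 0 to 4 °C, 48 h; aq. NH4Cl
Reagents that add atoms: none
Why: Zinc-ProPhenol asymmetric alkynylation, in which the chiral dinuclear zinc alkoxide binds both the aldehyde and the alkynylzinc and delivers the alkynyl group to one carbonyl face, setting the carbinol centre (S) under catalyst control.

**Step 2**
Reactants: 3 (S)-1-(4-methoxyphenyl)-3-(trimethylsilyl)prop-2-yn-1-ol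
Product: 4 (R)-1-(4-methoxyphenyl)prop-2-yn-1-ol
Conditions: K2CO3 (0.2 equiv), MeOH, 0 °C to rt, 1 h
Reagents that add atoms: none
Why: Base-catalysed protodesilylation of the C(sp)–Si bond leaves the stereocentre untouched; the descriptor changes from S to R only because ethynyl now ranks below the aryl group.

**Step 3**
Reactants: 4 (R)-1-(4-methoxyphenyl)prop-2-yn-1-ol (1.3 equiv); 5 4-(methoxymethoxy)benzaldehyde
Product: 6 (1S,4S)-1-(4-methoxyphenyl)-4-[4-(methoxymethoxy)phenyl]but-2-yne-1,4-diol
Conditions: Me2Zn (4 equiv), 2,6-bis{[(2R)-2-(hydroxydiphenylmethyl)pyrrolidin-1-yl]methyl}-4-methylphenol (20 mol %), Ph3PO (40 mol %), toluene, 4 °C, 48 h; aq. NH4Cl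
Reagents that add atoms: none
Why: Second zinc-ProPhenol asymmetric alkynylation (extra Me2Zn first turns the free OH into a zinc alkoxide), in which the same ligand sets the new carbinol centre (S) with little influence from the remote existing centre, and two successive selections raise the ee of the S,S-diol above that of either step.

**Step 4**
Reactants: 7 2,4,6-trihydroxybenzaldehyde
Product: 8 2-hydroxy-4,6-bis(methoxymethoxy)benzaldehyde
Conditions: MOMCl (2.1 equiv), iPr2NEt (2.5 equiv), CH2Cl2, 0 °C to rt
Reagents that add atoms: chloromethyl methyl ether (MOMCl), COCCl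
Why: Selective phenol O-alkylation (Williamson type), in which the 4-OH and one ortho OH react while the other ortho OH stays free because it is hydrogen-bonded to the formyl oxygen.

**Step 5**
Reactants: 6 (1S,4S)-1-(4-methoxyphenyl)-4-[4-(methoxymethoxy)phenyl]but-2-yne-1,4-diol; 8 2-hydroxy-4,6-bis(methoxymethoxy)benzaldehyde (2.4 equiv)
Product: 9 2,2'-{[(1R,4R)-1-(4-methoxyphenyl)-4-[4-(methoxymethoxy)phenyl]but-2-yne-1,4-diyl]bis(oxy)}bis[4,6-bis(methoxymethoxy)benzaldehyde]
Conditions: PPh3 (2.6 equiv), DIAD (2.6 equiv), toluene, −20 °C to rt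
Reagents that add atoms: none
Why: Double Mitsunobu etherification, in which each oxyphosphonium is displaced by the acidic salicylaldehyde-type phenoxide in an SN2 step with inversion (S,S to R,R), and elimination cannot compete because neither carbinol carbon has a β-hydrogen.

**Step 6**
Reactants: 9 2,2'-{[(1R,4R)-1-(4-methoxyphenyl)-4-[4-(methoxymethoxy)phenyl]but-2-yne-1,4-diyl]bis(oxy)}bis[4,6-bis(methoxymethoxy)benzaldehyde]
Product: 12 (2S,3R)-5,7-bis(methoxymethoxy)-3-{(2S,3R)-5,7-bis(methoxymethoxy)-2-[4-(methoxymethoxy)phenyl]-4-oxochroman-3-yl}-2-(4-methoxyphenyl)chroman-4-one, via unit-1-cyclised enone aldehyde 10 (not isolated), via unit-2-cyclised enone aldehyde 11 (not isolated)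
Conditions: 3-(2,4,6-trimethylphenyl)-5,6,7,8-tetrahydro-4H-cyclohepta[d][1,3]thiazol-3-ium perchlorate (20 mol %), K2CO3 (40 mol %), THF (0.05 M), 70 °C, 24 h
Reagents that add atoms: none
Why: Proposed new method: the thiazol-2-ylidene turns each aldehyde into a Breslow intermediate (acyl anion equivalent), the first of which adds to the unactivated alkyne in a concerted Conia-ene-type 6-exo-dig hydroacylation to give the (E)-3-alkylidene flavanone 10 or 11, whose enone β-carbon is then attacked by the second Breslow intermediate in an intramolecular Stetter reaction (closest known chemistry: carbene-catalysed alkyne hydroacylation–Stetter cascades of 2-propargyloxybenzaldehydes), and the two new α-keto centres C3 and C3'' epimerise under the basic conditions to the diequatorial 2,3-trans arrangement dictated by the fixed C2 and C2'' centres.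

**Step 7**
Reactants: 12 (2S,3R)-5,7-bis(methoxymethoxy)-3-{(2S,3R)-5,7-bis(methoxymethoxy)-2-[4-(methoxymethoxy)phenyl]-4-oxochroman-3-yl}-2-(4-methoxyphenyl)chroman-4-one
Product: 13 (2S,3R)-5,7-dihydroxy-3-[(2S,3R)-5,7-dihydroxy-2-(4-hydroxyphenyl)-4-oxochroman-3-yl]-2-(4-methoxyphenyl)chroman-4-one
Conditions: 3 M aq. HCl, MeOH/THF, 50 °C, 4 h
Reagents that add atoms: none
Why: Acid-catalysed acetal methanolysis removes all five MOM ethers, while the aryl methyl ether, the ketones and the four stereocentres are untouched because no base is present to open the pyranone rings or enolise them.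

**Compound list**
1 | 4-methoxybenzaldehyde | COc1ccc(C=O)cc1 | starting material
2 | ethynyltrimethylsilane | C#C[Si](C)(C)C | starting material
3 | (S)-1-(4-methoxyphenyl)-3-(trimethylsilyl)prop-2-yn-1-ol | COc1ccc([C@H](O)C#C[Si](C)(C)C)cc1 | intermediate
4 | (R)-1-(4-methoxyphenyl)prop-2-yn-1-ol | COc1ccc([C@H](O)C#C)cc1 | intermediate
5 | 4-(methoxymethoxy)benzaldehyde | COCOc1ccc(C=O)cc1 | starting material
6 | (1S,4S)-1-(4-methoxyphenyl)-4-[4-(methoxymethoxy)phenyl]but-2-yne-1,4-diol | COc1ccc([C@H](O)C#C[C@@H](O)c2ccc(OCOC)cc2)cc1 | intermediate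
7 | 2,4,6-trihydroxybenzaldehyde | O=Cc1c(O)cc(O)cc1O | starting material
8 | 2-hydroxy-4,6-bis(methoxymethoxy)benzaldehyde | O=Cc1c(O)cc(OCOC)cc1OCOC | intermediate
9 | 2,2'-{[(1R,4R)-1-(4-methoxyphenyl)-4-[4-(methoxymethoxy)phenyl]but-2-yne-1,4-diyl]bis(oxy)}bis[4,6-bis(methoxymethoxy)benzaldehyde] | COc1ccc([C@@H](Oc2cc(OCOC)cc(OCOC)c2C=O)C#C[C@H](Oc2cc(OCOC)cc(OCOC)c2C=O)c2ccc(OCOC)cc2)cc1 | intermediate
10 | unit-1-cyclised enone aldehyde: 2-{(1S,2E)-2-[(2R)-5,7-bis(methoxymethoxy)-2-(4-methoxyphenyl)-4-oxochroman-3-ylidene]-1-[4-(methoxymethoxy)phenyl]ethoxy}-4,6-bis(methoxymethoxy)benzaldehyde | COc1ccc([C@H]2Oc3cc(OCOC)cc(OCOC)c3C(=O)/C2=C/[C@H](Oc2cc(OCOC)cc(OCOC)c2C=O)c2ccc(OCOC)cc2)cc1 | intermediate (not isolated)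
11 | unit-2-cyclised enone aldehyde: 2-{(1S,2E)-2-[(2R)-5,7-bis(methoxymethoxy)-2-[4-(methoxymethoxy)phenyl]-4-oxochroman-3-ylidene]-1-(4-methoxyphenyl)ethoxy}-4,6-bis(methoxymethoxy)benzaldehyde | COc1ccc([C@@H](Oc2cc(OCOC)cc(OCOC)c2C=O)/C=C2/C(=O)c3c(OCOC)cc(OCOC)cc3O[C@@H]2c2ccc(OCOC)cc2)cc1 | intermediate (not isolated)
12 | (2S,3R)-5,7-bis(methoxymethoxy)-3-{(2S,3R)-5,7-bis(methoxymethoxy)-2-[4-(methoxymethoxy)phenyl]-4-oxochroman-3-yl}-2-(4-methoxyphenyl)chroman-4-one | COc1ccc([C@H]2Oc3cc(OCOC)cc(OCOC)c3C(=O)[C@@H]2[C@H]2C(=O)c3c(OCOC)cc(OCOC)cc3O[C@@H]2c2ccc(OCOC)cc2)cc1 | intermediate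
13 | (2S,3R)-5,7-dihydroxy-3-[(2S,3R)-5,7-dihydroxy-2-(4-hydroxyphenyl)-4-oxochroman-3-yl]-2-(4-methoxyphenyl)chroman-4-one | COc1ccc([C@H]2Oc3cc(O)cc(O)c3C(=O)[C@@H]2[C@H]2C(=O)c3c(O)cc(O)cc3O[C@@H]2c2ccc(O)cc2)cc1 | target

**Totals**
Total step count: 7. Longest linear sequence: 6 steps (steps 1, 2, 3, 5, 6, 7).

**Steps most likely to fail**

Step 6 (most at risk). The aldehydes are flanked by two ortho oxygens and are electron-rich, so Breslow-intermediate formation may be slow. The intermediate enones 10 and 11 can also drift to the 3-alkyl flavone under base before the Stetter closure. The fallback sets out from 9 and comes back at 12, replacing the two-electron carbene chemistry by one-electron acyl umpolung. In a thiol-catalysed radical chain (tert-dodecanethiol 30 mol %, AIBN, chlorobenzene, 80 °C) the thiyl radical abstracts the aldehydic hydrogen. The nucleophilic acyl radical closes 6-exo-dig onto the alkyne and the vinyl radical takes hydrogen from the thiol to give 10 or 11. The second acyl radical adds 6-exo-trig to the enone β-carbon and the α-keto radical is quenched by the thiol. Because no base is present during bond formation, the flavone drift is suppressed. A final treatment with DBU (10 mol %, THF, rt) equilibrates C3 and C3'' to the trans,trans isomer 12. Compounds outside the list made on this path: none F0.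

Step 5. The carbinols are benzylic, propargylic and carry donor aryl groups, so the oxyphosphonium may ionise and erode the configuration, and the second etherification is hindered. The fallback sets out from 6 and comes back at 9, separating activation from displacement. Ms2O and Et3N in CH2Cl2 at −40 °C give, with retention, (1S,4S)-1-(4-methoxyphenyl)-4-[4-(methoxymethoxy)phenyl]but-2-yne-1,4-diyl bis(methanesulfonate) F1. This is kept cold and displaced at once by the caesium salt of 8 (Cs2CO3, DMF, −40 to 0 °C) in a direct SN2 step with inversion at both centres, giving 9.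

Step 3. The zinc alkoxide formed from the free hydroxyl of 4 may aggregate with the catalyst and lower rate or selectivity. The fallback sets out from 4 and comes back at 6, setting the stereocentres by ketone reduction instead of C–C bond formation. The dianion of 4 (n-BuLi 2.1 equiv, THF, −78 °C) adds to 5 to give (1S)-1-(4-methoxyphenyl)-4-[4-(methoxymethoxy)phenyl]but-2-yne-1,4-diol as a mixture of C4 epimers F2. MnO2 in CH2Cl2 oxidises both carbinols to 1-(4-methoxyphenyl)-4-[4-(methoxymethoxy)phenyl]but-2-yne-1,4-dione F3. Double asymmetric transfer hydrogenation with RuCl(p-cymene)(TsDPEN) in iPrOH, using the catalyst enantiomer that gives the S,S-diol, then sets both centres together and returns 6.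

**Further compounds**
F0 | step 6 | none | none
F1 | step 5 | (1S,4S)-1-(4-methoxyphenyl)-4-[4-(methoxymethoxy)phenyl]but-2-yne-1,4-diyl bis(methanesulfonate) | COc1ccc([C@H](OS(C)(=O)=O)C#C[C@@H](OS(C)(=O)=O)c2ccc(OCOC)cc2)cc1
F2 | step 3 | (1S)-1-(4-methoxyphenyl)-4-[4-(methoxymethoxy)phenyl]but-2-yne-1,4-diol, mixture of C4 epimers | COc1ccc([C@H](O)C#CC(O)c2ccc(OCOC)cc2)cc1
F3 | step 3 | 1-(4-methoxyphenyl)-4-[4-(methoxymethoxy)phenyl]but-2-yne-1,4-dione | COc1ccc(C(=O)C#CC(=O)c2ccc(OCOC)cc2)cc1
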